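## Structural features

The target is a briarane. A cyclohexane (ring A: C1, C14, C13, C12, C11, C10) is trans-fused through C1–C10 to a ten-membered carbocycle (C1 to C10), and a γ-lactone (C7, C8, C17, C19 and the C7 oxygen) is fused to the large ring at C7–C8. Eleven stereocentres form one unbroken array, C2–C1(–C14)–C10(–C11–C12)–C9–C8(–C17)–C7–C6, with C1 quaternary and C8 a tertiary carbinol. Seven oxygen functions end in five different states: isobutyrate (C2), acetates (C9, C14), isovalerate (C12), free tertiary hydroxyl (C8), lactone (C7) and spiro-epoxide (C11–C20). The fragile elements are the spiro-epoxide, the secondary allylic chloride at C6 (which closes to an epoxide if a free C7 alkoxide is present), the β-hydroxy lactone, and esters next to free or latent hydroxyls (acyl migration). The real difficulty is closing the ten-membered ring between C7, which sits next to the fully substituted C8, and C6, which must carry chlorine anti to the C7 oxygen. The feature used for this is the triad C5(=C16H2)–C6(Cl)–C7(O): it is the pattern left when a 3-chloroallyl metal bound at C16 transfers its C6 terminus to a C7 aldehyde, so C6–C7 can be both the ring-closing bond and the source of two stereocentres. In ring A, the cis-1,3 oxygens at C12 and C14, the trans C2 and C9 branches and the cis relation of C14–O to C2 match an endo [4+2] adduct of a 1,3-dioxygenated diene with an (E)-2-methyl enal.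

## Logic of the disconnections

49 to 47: the acyl C–O bond of the C12 ester and the C11–O and C20–O bonds of the epoxide are cut last. The epoxide is the most sensitive group, and its oxygen lies on the face of the C12 oxygen, so a free C12 hydroxyl can deliver the oxidant before it is acylated. The forward steps must prefer C11=C20 over C5=C16, and the secondary C12 hydroxyl over the tertiary C8 hydroxyl.

47 to 44: the two O–Si bonds, the C14 acetate C–O bond and the lactone bond O7–C19 are cut. This returns to a hydroxy ester, which is what an aldehyde addition leaves. Lactonisation must be run under acid, because a basic C7 alkoxide next to C6–Cl would close to an epoxide.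

44 to 42: the C6–C7 bond is cut. This opens the ten-membered ring, removes both chlorohydrin stereocentres and moves the C5=C16 double bond back to C5=C6. What remains is a monocyclic aldehyde with an allylic bromide. The forward step needs γ-selective allyl transfer, anti Cl/O geometry, the correct aldehyde face and no reaction at the vinylic C–Cl bond.

42 to 39: the C7 aldehyde goes back to a primary alcohol, C16–Br to a primary allylic alcohol, and the C7, C14 and C16 hydroxyls to PMB ethers. One deprotection then serves three positions. Bromination must choose the allylic primary hydroxyl, and oxidation the remaining primary one.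

39 to 34 + 37: the C8–C17 bond is cut. A propanoate enolate equivalent adding to a C8 ketone gives the tertiary carbinol and C17 in one step. The addition must be non-basic (an acetate sits on O9), must take the Felkin–Anh face and must give the syn pair.

34 to 30 + 31: the C5=C6 double bond is cut (carbonyl olefination) and the C8 carbonyl is masked as a dithiane. The vinyl chloride geometry need not be controlled. The olefination must meet only one ketone.

30 to 20 + 24: the C8–C9 bond, the C9–H bond and the acyl groups on O2 and O9 are cut. An acyl anion equivalent opens a lactone that ties O2 to C9, which frees O2 and C9 in distinguishable form. The forward steps need acylation of a hindered lactone and Felkin–Anh reduction at C9.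

20 to 14: the C11–C20 bond and the C12–H bond are cut. C20 enters as an aminomethyl group α to a C12 ketone. Enolisation must occur on the C11 side, and hydride must give the axial C12 alcohol.

14 to 5 + 10: the C2–C3 bond and the lactone O–C9 bond are cut. The side chain C3–C5 with C16 arrives as a Grignard reagent. Chelation by the C14 ether must set C2.

5 to 3 + 4: the C1–C14 and C10–C11 bonds are cut. One cycloaddition gives ring A, the quaternary C1 and the C10 and C14 centres. It needs endo and facial control and attack on C=C, not C=O.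

3 to 1, 10 to 6, 24 to 21 and 37 to 35 are functional-group changes on commercial materials.

## Other disconnections considered

Alternative 1: The cut is C11–C12 of ring A together with O–C20. An open-chain C12 oxime is oxidised with hypochlorite to a nitrile oxide, which adds to the C11=C20 vinyl group on C10 and gives isoxazoline A1.
- In its favour: ring A and C20 are set in one dependable concerted step, and C20 is attached to C11 without any question of enolate regiochemistry. On this point it is better than step 10 of the chosen plan.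
- Against it here: C1 (quaternary) and C10 must be built beforehand in an open chain, whereas the chosen cycloaddition sets C1, C10 and C14 at once. After N–O cleavage the β-hydroxy ketone still needs dehydration, reduction and epoxidation, about as many operations as steps 10 to 12 and 30.
- Comparison: structurally it covers ring A only and would still need a closure of the ten-membered ring, for which the chromium step could serve. Mechanistically both are reliable. In step count it is equal at best.

Alternative 2: The cut is C1–C10, made across a fourteen-membered ring. A boron Lewis acid opens a C1–C14 epoxide, the allylsilane terminus C10 attacks C1, and loss of silicon leaves C11=C20, giving A2.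
- In its favour: both carbocycles, the quaternary centre and C10 form in one step along a biosynthesis-like path. For skeleton construction per step it is better than the chosen plan.
- Against it here: the macrocyclic precursor needs its own ring closure, a defined epoxide and a defined allylsilane geometry. The stereochemical course depends on macrocycle conformation, and the tertiary cation can eliminate or shift. A2 also lacks the C12 oxygen, the C8 hydroxyl, the C17 centre, the epoxide and the C6 chloride.
- Comparison: step economy is superior early and inferior late, since the chosen plan carries every oxygen from the start. The cationic mechanism is less predictable than the closed chromium chair.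

Alternative 3: The cuts are C9–C10 and C1–C2. A copper-catalysed vinyl Grignard addition at C10 of a 2-methylcyclohexenone gives the C1 enolate, which adds to the C2 aldehyde and gives A3.
- In its favour: C1, C2 and C10 are set in one flask, and the side chain with C16 arrives intact. C11 is a protected ketone, so the methylene can be made by olefination without a regiochemical question. On that point it is better than the chosen plan.
- Against it here: the aldol must control the enolate face and the aldehyde face by simple diastereoselection and can revert. The C14 ketone must later be reduced to the axial alcohol. The C10 vinyl group must be cleaved oxidatively in the presence of the 1,1-disubstituted alkene of A3.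
- Comparison: it replaces only the early phase and could feed the same endgame. Two bonds per flask equals the cycloaddition in bond count, but the cycloaddition fixes the C1/C10 relation by alkene geometry and not by face selection.

Key step: step 27

Remarks before the steps:
- Abbreviations: PMB = 4-methoxybenzyl, TBS = tert-butyldimethylsilyl, TES = triethylsilyl; briarane numbering is used for all ring A and chain positions.
- Check of the key-step structures: the seco aldehyde and the ring-closed chlorohydrin agree with 49 at every shared stereocentre, and the anti relation of Cl and O along C5–C6–C7–C8 that the chair delivers is the one present in 49. No descriptor needed correction.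
- Design changes in the precursor (skeleton and disconnection unchanged):
  - TBS replaces TES on the allylic C12 oxygen for stability; TES stays on the tertiary C8 oxygen as a bulky, non-chelating group.
  - C14 is left as a free hydroxyl and acetylated right after ring closure, so all three PMB ethers fall in one operation.
  - The aldehyde is made last, after the bromide.
  - Lactonisation is run under acid.
- Assumption: the (R)-oxazaborolidinium catalyst is taken to expose the enal face that leads to 5 as drawn; if the sense is opposite, the (S)-catalyst is used.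
- Assumption: the Wittig step gives both C5=C6 isomers; the (E) isomer is drawn for 33 to 43 and the mixture is carried on, because both give the same allylchromium species.

Step 1
Reactants: 1 (E)-4-methoxybut-3-en-2-one
Product: 2 (E)-4-[(4-methoxybenzyl)oxy]but-3-en-2-one
Conditions: 4-MeOC6H4CH2OH, PPTS (cat.), toluene, 80 °C, MeOH distilled off
Reagents that add atoms: 4-methoxybenzyl alcohol, COc1ccc(CO)cc1
Why: Acid-catalysed transetherification (addition–elimination at the β-carbon of the vinylogous ester); removal of methanol drives the exchange and the (E) enone is the stable isomer.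

Step 2
Reactants: 2 (E)-4-[(4-methoxybenzyl)oxy]but-3-en-2-one
Product: 3 (E)-1-[(4-methoxybenzyl)oxy]-3-(tert-butyldimethylsilyloxy)buta-1,3-diene
Conditions: t-BuMe2SiOTf, Et3N, Et2O, 0 °C
Reagents that add atoms: tert-butyldimethylsilyl triflate, CC(C)(C)[Si](C)(C)OS(=O)(=O)C(F)(F)F
Why: Soft enolisation and O-silylation at the only enolisable position (the methyl group) gives the 1-alkoxy-3-silyloxy diene; the C1=C2 geometry is untouched.

Step 3
Reactants: 3 (E)-1-[(4-methoxybenzyl)oxy]-3-(tert-butyldimethylsilyloxy)buta-1,3-diene; 4 ethyl (E)-3-methyl-4-oxobut-2-enoate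
Product: 5 ring A cycloadduct (ethyl 6-formyl-6-methyl-5-PMB-oxy-3-TBS-oxycyclohex-3-ene-1-carboxylate; formyl cis to the PMB ether and trans to the ester; C1, C10, C14 as in the target)
Conditions: (R)-3,3-diphenyl-1-(2-methylphenyl)tetrahydro-1H,3H-pyrrolo[1,2-c][1,3,2]oxazaborole·HN(SO2CF3)2 (15 mol%), CH2Cl2, −78 °C
Reagents that add atoms: none
Why: Lewis-acid-catalysed Diels–Alder reaction: the boron cation binds the formyl group, the nucleophilic diene terminus C11 bonds to C10 and C14 to C1; the (E) geometry of 4 fixes C2 trans to C9, the endo position of the complexed formyl group puts C14–O cis to C2, and the catalyst face sets the absolute configuration.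

Step 4
Reactants: 6 ethyl 4-chloro-3-oxobutanoate
Product: 7 ethyl 4-[(4-methoxybenzyl)oxy]-3-oxobutanoate
Conditions: 4-MeOC6H4CH2OH, NaH (2.2 equiv), THF, 0 °C to rt
Reagents that add atoms: 4-methoxybenzyl alcohol, COc1ccc(CO)cc1
Why: SN2 displacement of the α-chloride by the alkoxide; the second equivalent of base holds the β-keto ester as its enolate and prevents self-condensation.

Step 5
Reactants: 7 ethyl 4-[(4-methoxybenzyl)oxy]-3-oxobutanoate
Product: 8 ethyl 2-{2-[(4-methoxybenzyloxy)methyl]-1,3-dioxolan-2-yl}acetate
Conditions: Me3SiOCH2CH2OSiMe3, Me3SiOTf (cat.), CH2Cl2, −78 to −20 °C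
Reagents that add atoms: 1,2-bis(trimethylsilyloxy)ethane, C[Si](C)(C)OCCO[Si](C)(C)C
Why: Silyl-triflate-catalysed ketalisation under aprotic conditions that leave the acid-sensitive PMB ether intact; the ketal masks the future C5 carbonyl.

Step 6
Reactants: 8 ethyl 2-{2-[(4-methoxybenzyloxy)methyl]-1,3-dioxolan-2-yl}acetate
Product: 9 2-{2-[(4-methoxybenzyloxy)methyl]-1,3-dioxolan-2-yl}ethanol
Conditions: LiAlH4, THF, 0 °C
Reagents that add atoms: none
Why: Hydride reduction of the ester to the primary alcohol (C3); ketal and ether are inert.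

Step 7
Reactants: 9 2-{2-[(4-methoxybenzyloxy)methyl]-1,3-dioxolan-2-yl}ethanol
Product: 10 2-(2-bromoethyl)-2-[(4-methoxybenzyloxy)methyl]-1,3-dioxolane
Conditions: CBr4, PPh3, imidazole, CH2Cl2, 0 °C
Reagents that add atoms: carbon tetrabromide, BrC(Br)(Br)Br
Why: Appel bromination of the primary alcohol; imidazole buffers the ketal against HBr.

Step 8
Reactants: 10 2-(2-bromoethyl)-2-[(4-methoxybenzyloxy)methyl]-1,3-dioxolane; 5 ring A cycloadduct
Product: 13 trans-fused γ-lactone (O2 to C9) carrying the C3–C5 ketal chain and the C12 silyl enol ether, via Grignard reagent 11 (not isolated), via magnesium alkoxide 12 (not isolated)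
Conditions: Mg, THF, 40 °C; then 5, CH2Cl2/THF, −78 °C to rt
Reagents that add atoms: none
Why: Chelation-controlled Grignard addition followed by lactonisation: magnesium bridges the aldehyde oxygen and the C14 ether oxygen, the nucleophile enters from the side of the small C15 methyl group (away from the C10 ring branch) and sets C2; on warming the C2 alkoxide acylates on the C9 ester, giving a lactone that protects both groups and locks ring A in the chair with C14–O axial.

Step 9
Reactants: 13 γ-lactone silyl enol ether
Product: 14 C12 ketone lactone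
Conditions: Bu4NF, AcOH, THF, 0 °C
Reagents that add atoms: none
Why: Fluoride cleaves the enol Si–O bond far faster than any other group; the AcOH buffer prevents β-elimination of the C14 ether from the β-alkoxy ketone.

Step 10
Reactants: 14 C12 ketone lactone
Product: 17 C12 axial alcohol with C11 dimethylaminomethyl group, via C11 lithium enolate 15 (not isolated), via Mannich ketone 16 (not isolated)
Conditions: LiN(iPr)2, THF, −78 °C; CH2=NMe2+ I−, −78 to −20 °C; then LiBH(s-Bu)3, −78 °C
Reagents that add atoms: N,N-dimethylmethyleneiminium iodide, C=[N+](C)C.[I-]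
Why: Kinetic deprotonation is expected at C11, away from the C14 oxygen (the C13 hydrogens are deactivated by the neighbouring C–O bond and the lactone α-hydrogen is less acidic); the Mannich reaction adds C20, and the bulky hydride attacks the locked chair equatorially because the axial C14 ether blocks the axial path, giving the axial C12 alcohol cis to C14–O (C11 is drawn equatorial and is destroyed in step 11).

Step 11
Reactants: 17 C12 alcohol with C11 dimethylaminomethyl group
Product: 19 C12 allylic alcohol with C11=C20 methylene, via amine N-oxide 18 (not isolated)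
Conditions: mCPBA (1.05 equiv), K2CO3, CH2Cl2, −20 °C; then toluene, 80 °C
Reagents that add atoms: none
Why: N-Oxidation and Cope elimination: the amine oxide removes the only β-hydrogen (C11–H) through a five-membered syn transition state, so the methylene forms regiospecifically without passing through a base-sensitive α-methylene ketone.

Step 12
Reactants: 19 C12 allylic alcohol
Product: 20 C12 TBS ether lactone
Conditions: t-BuMe2SiOTf, 2,6-lutidine, CH2Cl2, −78 to 0 °C
Reagents that add atoms: tert-butyldimethylsilyl triflate, CC(C)(C)[Si](C)(C)OS(=O)(=O)C(F)(F)F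
Why: Silylation of the hindered axial alcohol with the reactive triflate; low temperature and the hindered base spare the ketal.

Step 13
Reactants: 21 1,3-dithiane
Product: 23 1,3-dithian-2-ylmethanol, via 2-lithio-1,3-dithiane 22 (not isolated)
Conditions: n-BuLi, THF, −30 °C; (CH2O)n, −30 °C to rt
Reagents that add atoms: formaldehyde (as paraformaldehyde), C=O
Why: C2 lithiation of the dithiane and addition to formaldehyde; the dithiane carbon becomes C8 and the new carbon C7.

Step 14
Reactants: 23 1,3-dithian-2-ylmethanol
Product: 24 2-[(4-methoxybenzyloxy)methyl]-1,3-dithiane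
Conditions: NaH, 4-MeOC6H4CH2Cl, Bu4NI (cat.), THF/DMF, 0 °C to rt
Reagents that add atoms: 4-methoxybenzyl chloride, COc1ccc(CCl)cc1
Why: Williamson ether synthesis; the PMB group on O7 matches those on O14 and O16.

Step 15
Reactants: 24 2-[(4-methoxybenzyloxy)methyl]-1,3-dithiane; 20 C12 TBS ether lactone
Product: 27 C2, C9 diol with the C8 dithiane, via lithiated dithiane 25 (not isolated), via acyl dithiane 26 (not isolated)
Conditions: n-BuLi, THF, −30 °C; then 20, −78 to −20 °C; then MeOH, NaBH4, 0 °C
Reagents that add atoms: none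
Why: The acyl anion equivalent opens the lactone at C9 (C8–C9 bond) and frees O2; hydride then adds to the C9 ketone by the Felkin–Anh path, with the quaternary C1 anti to the hydride and the bulky dithiane carbon next to H10, which gives the C9 configuration of the target.

Step 16
Reactants: 27 C2, C9 diol
Product: 28 C2 isobutyrate with free C9 hydroxyl
Conditions: (i-PrCO)2O, Et3N, DMAP (cat.), CH2Cl2, 0 °C
Reagents that add atoms: isobutyric anhydride, CC(C)C(=O)OC(=O)C(C)C
Why: Site-selective acylation: the C2 hydroxyl has a CH2 neighbour, whereas the C9 hydroxyl is flanked by the fully substituted dithiane carbon and the ring methine and should not react with the branched anhydride at 0 °C.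

Step 17
Reactants: 28 C2 isobutyrate
Product: 29 C2 isobutyrate C9 acetate
Conditions: Ac2O, pyridine, DMAP, 40 °C
Reagents that add atoms: acetic anhydride, CC(=O)OC(C)=O
Why: Forced acetylation of the remaining hindered secondary alcohol with the smaller anhydride.

Step 18
Reactants: 29 C2 isobutyrate C9 acetate
Product: 30 C5 ketone
Conditions: PPTS, acetone/H2O (10:1), 55 °C
Reagents that add atoms: water, O
Why: Mild ketal hydrolysis; the dithiane, silyl ether, PMB ethers and esters are stable, and 30 contains no other ketone.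

Step 19
Reactants: 30 C5 ketone; 31 (chloromethyl)triphenylphosphonium chloride
Product: 33 C5=C6 vinyl chloride (E/Z mixture, E drawn), via chloromethylene ylide 32 (not isolated)
Conditions: NaN(SiMe3)2, THF, −78 °C; then 30, −78 °C to rt
Reagents that add atoms: none
Why: Wittig chloromethylenation of the unhindered α-alkoxy ketone; the geometry is left uncontrolled because both isomers lead to the same allylchromium species in step 27, and the esters do not react with the ylide.

Step 20
Reactants: 33 C5=C6 vinyl chloride
Product: 34 C8 ketone (C9 acetate, C7 PMB ether)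
Conditions: MeI, CaCO3, MeCN/H2O (4:1), 45 °C
Reagents that add atoms: water, O
Why: Alkylative dithiane hydrolysis (S-methylation, then hydrolysis of the sulfonium) under neutral conditions that spare the vinyl chloride, the methylene, the PMB ethers and the acetate next to the new ketone.

Step 21
Reactants: 35 methyl propanoate
Product: 37 (E)-1-methoxy-1-(trimethylsilyloxy)prop-1-ene, via lithium ester enolate 36 (not isolated)
Conditions: LiN(iPr)2, THF, −78 °C; Me3SiCl
Reagents that add atoms: chlorotrimethylsilane, C[Si](C)(C)Cl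
Why: Kinetic ester enolisation in THF and O-silylation give the silyl ketene acetal that carries C17, C18 and C19.

Step 22
Reactants: 34 C8 ketone; 37 (E)-1-methoxy-1-(trimethylsilyloxy)prop-1-ene
Product: 38 C8 tertiary alcohol with the C17 methyl ester branch
Conditions: MgBr2·OEt2 (3 equiv), CH2Cl2, −78 to −30 °C; aq. NaHCO3
Reagents that add atoms: none
Why: Mukaiyama aldol addition without free alkoxide, so the O9 acetate cannot migrate: MgBr2 binds the C8 carbonyl together with the C7 ether oxygen; the nucleophile adds anti to the C9–O bond with C7 next to H9 (Felkin–Anh), which sets C8, and the open transition state keeps the C18 methyl away from the bulky C9 branch, which sets C17 syn.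

Step 23
Reactants: 38 C8 tertiary alcohol
Product: 39 C8 TES ether
Conditions: Et3SiOTf, 2,6-lutidine, CH2Cl2, −40 to 0 °C
Reagents that add atoms: triethylsilyl triflate, CC[Si](CC)(CC)OS(=O)(=O)C(F)(F)F
Why: Silylation of the tertiary alcohol with the reactive triflate; the TES group later serves as the bulky non-chelating substituent next to the aldehyde.

Step 24
Reactants: 39 C8 TES ether
Product: 40 triol (free hydroxyls at C7, C14 and C16)
Conditions: DDQ (4 equiv), CH2Cl2/pH 7 buffer, 0 °C to rt
Reagents that add atoms: none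
Why: Oxidative cleavage of all three PMB ethers in one operation; silyl ethers, esters, the vinyl chloride and the methylene are inert to DDQ.

Step 25
Reactants: 40 triol
Product: 41 C16 allylic bromide (C7 and C14 hydroxyls free)
Conditions: CBr4, PPh3 (1.1 equiv), 2,6-lutidine, CH2Cl2, −40 °C
Reagents that add atoms: carbon tetrabromide, BrC(Br)(Br)Br
Why: Appel bromination is fastest at the unhindered primary allylic hydroxyl; the C7 hydroxyl is neopentyl-like (next to the quaternary C8) and the C14 hydroxyl is a hindered axial secondary alcohol.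

Step 26
Reactants: 41 C16 allylic bromide
Product: 42 seco C7 aldehyde (C16 bromide, C6 vinyl chloride, C14 hydroxyl, C12 TBS ether, C8 TES ether)
Conditions: TEMPO (cat.), PhI(OAc)2, CH2Cl2, rt
Reagents that add atoms: none
Why: Oxoammonium oxidation takes the primary alcohol and leaves the secondary C14 hydroxyl and the allylic bromide; the aldehyde has no α-hydrogen and is used at once.

Step 27
Reactants: 42 seco C7 aldehyde
Product: 44 ten-membered C6 chloro C7 hydroxy ester, via allylchromium dichloride 43 (not isolated)
Conditions: CrCl2 (8 equiv), THF, slow addition of 42 to reach about 2 mM, rt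
Reagents that add atoms: none
Why: Proposed new method: two equivalents of CrCl2 (divalent chromium) reduce the allylic C–Br bond by two single-electron transfers to the allylchromium dichloride 43 (trivalent chromium), which can equilibrate by 1,3-metal shift so that chromium sits on C16 with chlorine trans to C16, whichever vinyl chloride isomer of 42 reacts. The C7 aldehyde then binds chromium and C6 attacks C7 through a six-membered chair (Cr, C16, C5, C6, C7, O) with allylic transposition, which creates the C5=C16 methylene. The closest known reaction types are the CrCl2-mediated Nozaki–Hiyama allylation used as a macrocyclisation and the γ-chloroallylboration of aldehydes to chlorohydrins; their combination in a ring closure with a 2-substituted γ-chloroallyl reagent is the new element. The ten-membered ring closes in the 10-exo-trig mode by C–C bond formation at the carbonyl carbon. C6 is set relative to C7 by the chair: equatorial chlorine gives the anti chlorohydrin along C5–C6–C7–C8. C7 is set by the C8 stereocentre: with the bulky, non-chelating triethylsilyloxy group anti to the incoming carbon (Felkin–Anh arrangement) the nucleophile passes the C17 branch while the forming ring holds C9 on the far side, which places O7 anti to O8. The step needs reaction at C–Br and not at the vinylic C–Cl or the esters, which nickel-free CrCl2 secures because it does not insert into alkenyl chlorides, and it needs ring closure over coupling between molecules, which slow addition at high dilution secures. The chromium alkoxide is only weakly basic, so neither epoxide closure of the chlorohydrin nor acyl migration is expected before the acidic lactonisation of step 28.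

Step 28
Reactants: 44 ten-membered C6 chloro C7 hydroxy ester
Product: 46 C14 acetate lactone with C8 TES and C12 TBS ethers, via hydroxy lactone 45 (not isolated)
Conditions: camphorsulfonic acid (cat.), CH2Cl2, rt; then Ac2O, pyridine, DMAP, 0 °C to rt
Reagents that add atoms: acetic anhydride, CC(=O)OC(C)=O
Why: Acid-catalysed 5-exo-trig lactonisation of O7 onto the C19 methyl ester (favoured by the fully substituted C8) removes the free C7 hydroxyl before any base is used; the only remaining hydroxyl, at C14, is then acetylated.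

Step 29
Reactants: 46 C14 acetate lactone bis-silyl ether
Product: 47 8,12-diol
Conditions: HF·pyridine, pyridine, THF, 0 °C to rt
Reagents that add atoms: none
Why: Buffered fluoride removes the tertiary TES and the secondary TBS ether together without touching the esters, the lactone or the allylic chloride.

Step 30
Reactants: 47 8,12-diol
Product: 48 11,20-epoxide with free C12 and C8 hydroxyls
Conditions: VO(acac)2 (5 mol%), t-BuOOH, CH2Cl2, 0 °C
Reagents that add atoms: tert-butyl hydroperoxide, CC(C)(C)OO
Why: Hydroxyl-directed epoxidation: the vanadium alkoxide of the axial allylic C12 hydroxyl delivers oxygen to the same face of C11=C20, which is the epoxide configuration of the target; C5=C16 is electron-poor (allylic chloride) and has no allylic hydroxyl.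

Step 31
Reactants: 48 11,20-epoxide
Product: 49 target (CNP0194902.1)
Conditions: i-BuCOCl, pyridine, DMAP (cat.), CH2Cl2, 0 °C
Reagents that add atoms: isovaleryl chloride, CC(C)CC(=O)Cl
Why: Acylation of the secondary C12 hydroxyl; the tertiary C8 hydroxyl does not react under these conditions.

## Compound list

1 | (E)-4-methoxybut-3-en-2-one | CO/C=C/C(C)=O | starting material
2 | (E)-4-[(4-methoxybenzyl)oxy]but-3-en-2-one | COc1ccc(CO/C=C/C(C)=O)cc1 | intermediate
3 | (E)-1-[(4-methoxybenzyl)oxy]-3-(tert-butyldimethylsilyloxy)buta-1,3-diene | COc1ccc(CO/C=C/C(=C)O[Si](C)(C)C(C)(C)C)cc1 | intermediate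
4 | ethyl (E)-3-methyl-4-oxobut-2-enoate | CCOC(=O)/C=C(\C)C=O | starting material
5 | ring A cycloadduct (formyl cis to PMB ether, trans to ester) | O=C[C@@]1(C)[C@@H](OCc2ccc(OC)cc2)C=C(O[Si](C)(C)C(C)(C)C)C[C@@H]1C(=O)OCC | intermediate
6 | ethyl 4-chloro-3-oxobutanoate | CCOC(=O)CC(=O)CCl | starting material
7 | ethyl 4-[(4-methoxybenzyl)oxy]-3-oxobutanoate | CCOC(=O)CC(=O)COCc1ccc(OC)cc1 | intermediate
8 | ethyl 2-{2-[(4-methoxybenzyloxy)methyl]-1,3-dioxolan-2-yl}acetate | CCOC(=O)CC1(COCc2ccc(OC)cc2)OCCO1 | intermediate
9 | 2-{2-[(4-methoxybenzyloxy)methyl]-1,3-dioxolan-2-yl}ethanol | OCCC1(COCc2ccc(OC)cc2)OCCO1 | intermediate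
10 | 2-(2-bromoethyl)-2-[(4-methoxybenzyloxy)methyl]-1,3-dioxolane | BrCCC1(COCc2ccc(OC)cc2)OCCO1 | intermediate
11 | Grignard reagent of 10 (not isolated) | Br[Mg]CCC1(COCc2ccc(OC)cc2)OCCO1 | intermediate
12 | C2 bromomagnesium alkoxide of the Grignard adduct (not isolated) | COc1ccc(COCC2(OCCO2)CC[C@H](O[Mg]Br)[C@@]3(C)[C@@H](OCc4ccc(OC)cc4)C=C(O[Si](C)(C)C(C)(C)C)C[C@@H]3C(=O)OCC)cc1 | intermediate
13 | trans-fused γ-lactone (O2–C9) with C3–C5 ketal chain and C12 silyl enol ether | COc1ccc(COCC2(OCCO2)CC[C@H](O3)[C@@]4(C)[C@@H](OCc5ccc(OC)cc5)C=C(O[Si](C)(C)C(C)(C)C)C[C@@H]4C3=O)cc1 | intermediate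
14 | C12 ketone lactone | COc1ccc(COCC2(OCCO2)CC[C@H](O3)[C@@]4(C)[C@@H](OCc5ccc(OC)cc5)CC(=O)C[C@@H]4C3=O)cc1 | intermediate
15 | C11 lithium enolate of 14 (not isolated) | COc1ccc(COCC2(OCCO2)CC[C@H](O3)[C@@]4(C)[C@@H](OCc5ccc(OC)cc5)CC(O[Li])=C[C@@H]4C3=O)cc1 | intermediate
16 | C11 Mannich ketone (not isolated; C11 drawn equatorial) | COc1ccc(COCC2(OCCO2)CC[C@H](O3)[C@@]4(C)[C@@H](OCc5ccc(OC)cc5)CC(=O)[C@@H](CN(C)C)[C@@H]4C3=O)cc1 | intermediate
17 | C12 axial alcohol with C11 dimethylaminomethyl group | COc1ccc(COCC2(OCCO2)CC[C@H](O3)[C@@]4(C)[C@@H](OCc5ccc(OC)cc5)C[C@@H](O)[C@@H](CN(C)C)[C@@H]4C3=O)cc1 | intermediate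
18 | amine N-oxide of 17 (not isolated) | COc1ccc(COCC2(OCCO2)CC[C@H](O3)[C@@]4(C)[C@@H](OCc5ccc(OC)cc5)C[C@@H](O)[C@@H](C[N+](C)(C)[O-])[C@@H]4C3=O)cc1 | intermediate
19 | C12 allylic alcohol with C11=C20 methylene | COc1ccc(COCC2(OCCO2)CC[C@H](O3)[C@@]4(C)[C@@H](OCc5ccc(OC)cc5)C[C@@H](O)C(=C)[C@@H]4C3=O)cc1 | intermediate
20 | C12 TBS ether lactone | COc1ccc(COCC2(OCCO2)CC[C@H](O3)[C@@]4(C)[C@@H](OCc5ccc(OC)cc5)C[C@@H](O[Si](C)(C)C(C)(C)C)C(=C)[C@@H]4C3=O)cc1 | intermediate
21 | 1,3-dithiane | C1CSCSC1 | starting material
22 | 2-lithio-1,3-dithiane (not isolated) | [Li]C1SCCCS1 | intermediate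
23 | 1,3-dithian-2-ylmethanol | OCC1SCCCS1 | intermediate
24 | 2-[(4-methoxybenzyloxy)methyl]-1,3-dithiane | COc1ccc(COCC2SCCCS2)cc1 | intermediate
25 | 2-lithio derivative of 24 (not isolated) | COc1ccc(COCC2([Li])SCCCS2)cc1 | intermediate
26 | C9 ketone (acyl dithiane) with free C2 hydroxyl (not isolated) | COc1ccc(COCC2(OCCO2)CC[C@H](O)[C@@]3(C)[C@@H](OCc4ccc(OC)cc4)C[C@@H](O[Si](C)(C)C(C)(C)C)C(=C)[C@@H]3C(=O)C5(COCc6ccc(OC)cc6)SCCCS5)cc1 | intermediate
27 | C2, C9 diol with C8 dithiane | COc1ccc(COCC2(OCCO2)CC[C@H](O)[C@@]3(C)[C@@H](OCc4ccc(OC)cc4)C[C@@H](O[Si](C)(C)C(C)(C)C)C(=C)[C@@H]3[C@H](O)C5(COCc6ccc(OC)cc6)SCCCS5)cc1 | intermediate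
28 | C2 isobutyrate with free C9 hydroxyl | COc1ccc(COCC2(OCCO2)CC[C@H](OC(=O)C(C)C)[C@@]3(C)[C@@H](OCc4ccc(OC)cc4)C[C@@H](O[Si](C)(C)C(C)(C)C)C(=C)[C@@H]3[C@H](O)C5(COCc6ccc(OC)cc6)SCCCS5)cc1 | intermediate
29 | C2 isobutyrate C9 acetate | COc1ccc(COCC2(OCCO2)CC[C@H](OC(=O)C(C)C)[C@@]3(C)[C@@H](OCc4ccc(OC)cc4)C[C@@H](O[Si](C)(C)C(C)(C)C)C(=C)[C@@H]3[C@H](OC(C)=O)C5(COCc6ccc(OC)cc6)SCCCS5)cc1 | intermediate
30 | C5 ketone | COc1ccc(COCC(=O)CC[C@H](OC(=O)C(C)C)[C@@]3(C)[C@@H](OCc4ccc(OC)cc4)C[C@@H](O[Si](C)(C)C(C)(C)C)C(=C)[C@@H]3[C@H](OC(C)=O)C5(COCc6ccc(OC)cc6)SCCCS5)cc1 | intermediate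
31 | (chloromethyl)triphenylphosphonium chloride | [Cl-].ClC[P+](c1ccccc1)(c1ccccc1)c1ccccc1 | starting material
32 | (chloromethylene)triphenylphosphorane (not isolated) | ClC=P(c1ccccc1)(c1ccccc1)c1ccccc1 | intermediate
33 | C5=C6 vinyl chloride (E/Z mixture, E drawn) | COc1ccc(COC/C(=C/Cl)CC[C@H](OC(=O)C(C)C)[C@@]3(C)[C@@H](OCc4ccc(OC)cc4)C[C@@H](O[Si](C)(C)C(C)(C)C)C(=C)[C@@H]3[C@H](OC(C)=O)C5(COCc6ccc(OC)cc6)SCCCS5)cc1 | intermediate
34 | C8 ketone | COc1ccc(COC/C(=C/Cl)CC[C@H](OC(=O)C(C)C)[C@@]3(C)[C@@H](OCc4ccc(OC)cc4)C[C@@H](O[Si](C)(C)C(C)(C)C)C(=C)[C@@H]3[C@H](OC(C)=O)C(=O)COCc5ccc(OC)cc5)cc1 | intermediate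
35 | methyl propanoate | CCC(=O)OC | starting material
36 | lithium (E)-enolate of methyl propanoate (not isolated) | C/C=C(\OC)O[Li] | intermediate
37 | (E)-1-methoxy-1-(trimethylsilyloxy)prop-1-ene | C/C=C(\OC)O[Si](C)(C)C | intermediate
38 | C8 tertiary alcohol with C17 methyl ester branch | COc1ccc(COC/C(=C/Cl)CC[C@H](OC(=O)C(C)C)[C@@]3(C)[C@@H](OCc4ccc(OC)cc4)C[C@@H](O[Si](C)(C)C(C)(C)C)C(=C)[C@@H]3[C@H](OC(C)=O)[C@](O)([C@@H](C)C(=O)OC)COCc5ccc(OC)cc5)cc1 | intermediate
39 | C8 TES ether | COc1ccc(COC/C(=C/Cl)CC[C@H](OC(=O)C(C)C)[C@@]3(C)[C@@H](OCc4ccc(OC)cc4)C[C@@H](O[Si](C)(C)C(C)(C)C)C(=C)[C@@H]3[C@H](OC(C)=O)[C@](O[Si](CC)(CC)CC)([C@@H](C)C(=O)OC)COCc5ccc(OC)cc5)cc1 | intermediate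
40 | triol (C7, C14, C16 hydroxyls) | OC/C(=C/Cl)CC[C@H](OC(=O)C(C)C)[C@@]1(C)[C@@H](O)C[C@@H](O[Si](C)(C)C(C)(C)C)C(=C)[C@@H]1[C@H](OC(C)=O)[C@](O[Si](CC)(CC)CC)([C@@H](C)C(=O)OC)CO | intermediate
41 | C16 allylic bromide | BrC/C(=C/Cl)CC[C@H](OC(=O)C(C)C)[C@@]1(C)[C@@H](O)C[C@@H](O[Si](C)(C)C(C)(C)C)C(=C)[C@@H]1[C@H](OC(C)=O)[C@](O[Si](CC)(CC)CC)([C@@H](C)C(=O)OC)CO | intermediate
42 | seco C7 aldehyde (key-step precursor) | BrC/C(=C/Cl)CC[C@H](OC(=O)C(C)C)[C@@]1(C)[C@@H](O)C[C@@H](O[Si](C)(C)C(C)(C)C)C(=C)[C@@H]1[C@H](OC(C)=O)[C@](O[Si](CC)(CC)CC)([C@@H](C)C(=O)OC)C=O | intermediate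
43 | C16 allylchromium dichloride (not isolated) | Cl[Cr](Cl)C/C(=C/Cl)CC[C@H](OC(=O)C(C)C)[C@@]1(C)[C@@H](O)C[C@@H](O[Si](C)(C)C(C)(C)C)C(=C)[C@@H]1[C@H](OC(C)=O)[C@](O[Si](CC)(CC)CC)([C@@H](C)C(=O)OC)C=O | intermediate
44 | ten-membered C6 chloro C7 hydroxy ester (key-step product) | C=C1CC[C@H](OC(=O)C(C)C)[C@@]2(C)[C@@H](O)C[C@@H](O[Si](C)(C)C(C)(C)C)C(=C)[C@@H]2[C@H](OC(C)=O)[C@](O[Si](CC)(CC)CC)([C@@H](C)C(=O)OC)[C@@H](O)[C@H]1Cl | intermediate
45 | 7,19-lactone with free C14 hydroxyl (not isolated) | C=C1CC[C@H](OC(=O)C(C)C)[C@@]2(C)[C@@H](O)C[C@@H](O[Si](C)(C)C(C)(C)C)C(=C)[C@@H]2[C@H](OC(C)=O)[C@]2(O[Si](CC)(CC)CC)[C@@H](C)C(=O)O[C@H]2[C@H]1Cl | intermediate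
46 | C14 acetate lactone with C8 TES and C12 TBS ethers | C=C1CC[C@H](OC(=O)C(C)C)[C@@]2(C)[C@@H](OC(C)=O)C[C@@H](O[Si](C)(C)C(C)(C)C)C(=C)[C@@H]2[C@H](OC(C)=O)[C@]2(O[Si](CC)(CC)CC)[C@@H](C)C(=O)O[C@H]2[C@H]1Cl | intermediate
47 | 8,12-diol | C=C1CC[C@H](OC(=O)C(C)C)[C@@]2(C)[C@@H](OC(C)=O)C[C@@H](O)C(=C)[C@@H]2[C@H](OC(C)=O)[C@]2(O)[C@@H](C)C(=O)O[C@H]2[C@H]1Cl | intermediate
48 | 11,20-epoxide with free C12 and C8 hydroxyls | C=C1CC[C@H](OC(=O)C(C)C)[C@@]2(C)[C@@H](OC(C)=O)C[C@@H](O)[C@]3(CO3)[C@@H]2[C@H](OC(C)=O)[C@]2(O)[C@@H](C)C(=O)O[C@H]2[C@H]1Cl | intermediate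
49 | CNP0194902.1 | C=C1CC[C@H](OC(=O)C(C)C)[C@@]2(C)[C@@H](OC(C)=O)C[C@@H](OC(=O)CC(C)C)[C@]3(CO3)[C@@H]2[C@H](OC(C)=O)[C@]2(O)[C@@H](C)C(=O)O[C@H]2[C@H]1Cl | target

## Step count and least certain steps

Total step count: 31. Longest linear sequence: 25 steps (steps 4 to 12, 15 to 20 and 22 to 31, from 6 to 49).

Step 27 (key step).
- What may go wrong: coupling between molecules instead of ring closure; protonation of the allylchromium species by the free C14 hydroxyl; loss of chloride from the isomer with chromium on C6; attack through C16 instead of C6; addition to the wrong aldehyde face. The last arises because the two carbon branches on C8 (C9 and C17) are of similar size and the ring strain of the ten-membered transition state may override the Felkin–Anh preference.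
- Fallback with known chemistry (ring closure by alkenyl halide addition, chlorine brought in afterwards by allylic transposition). It sets out from compound 30 and comes back at compound 46.
  - Wittig bromomethylenation of 30 with Ph3P=CHBr would give the vinyl bromide F1.
  - Dithiane hydrolysis, Mukaiyama aldol addition and silylation as in steps 20, 22 and 23 would give the C8 ketone F2, the tertiary alcohol F3 and the TES ether F4.
  - DDQ would give the triol F5. Selective silylation of the primary allylic hydroxyl (t-BuMe2SiCl, imidazole, −20 °C) would give the C16 TBS ether F6, and TEMPO/PhI(OAc)2 the aldehyde F7.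
  - A Nozaki–Hiyama–Kishi macrocyclisation with NiCl2 (cat.)/CrCl2 in DMSO/THF would join C6 to C7 and give the cyclic 5-ene 7-ol F8; both alkene isomers can be used because the geometry is lost later.
  - Lactonisation and C14 acetylation as in step 28 would give the lactone F9. HF·pyridine/pyridine at 0 °C would free the primary allylic hydroxyl to give F10.
  - SOCl2 in Et2O would then chlorinate with allylic transposition (SNi′), placing chlorine on C6 and the double bond at C5=C16, which is compound 46.

Step 3.
- What may go wrong: addition of the very nucleophilic diene to the formyl C=O (hetero-cycloaddition or aldol-type addition) instead of the C=C bond; incomplete endo or facial control for a β-substituted 2-methyl enal; binding of the catalyst by the ether oxygens.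
- Fallback (covalent auxiliary and thermal cycloaddition in place of catalyst control). It sets out from compound 3 and comes back at compound 13.
  - A Wittig reaction of (1R,2S,5R)-menthyl glyoxylate with 2-(triphenylphosphoranylidene)propanal would give the menthyl dienophile F11.
  - Its uncatalysed cycloaddition with 3 (toluene, 60 °C) would give diastereomeric adducts that can be separated by chromatography or crystallisation.
  - The desired menthyl ester cycloadduct F12 would give 13 under the conditions of step 8, with loss of menthol in the lactonisation.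

Step 10.
- What may go wrong: deprotonation on the C13 side followed by β-elimination of the C14 ether; deprotonation at C10 with epimerisation. The two α-methylene groups of the ketone differ only by their neighbours.
- Fallback (C20 brought in before the cycloaddition, where only one enolisable position exists). It sets out from compound 3 and comes back at compound 19.
  - ZnBr2-catalysed phenylthiomethylation of the silyl enol ether 3 with PhSCH2Cl would give the β-phenylthio ketone F13, and silylation as in step 2 the 4-substituted diene F14.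
  - The cycloaddition of step 3 would give the cycloadduct F15, the conditions of step 8 the lactone F16, and fluoride as in step 9 the ketone F17.
  - LiBH(s-Bu)3 would give the axial alcohol F18 and NaIO4 the sulfoxide F19.
  - Thermal syn-elimination of F19 (toluene, 110 °C, CaCO3) would give 19.

Step 15.
- What may go wrong: slow acylation of the fully substituted dithiane anion by the hindered lactone carbonyl; competing deprotonation at C10, which is allylic and α to the carbonyl; incomplete Felkin–Anh control in the reduction.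
- Fallback (addition at the aldehyde oxidation level, then oxidation and reduction). It sets out from compound 20 and comes back at compound 28.
  - i-Bu2AlH at −78 °C would give the lactol F20.
  - The lithiated dithiane 25 would add to its open hydroxy aldehyde form to give the diol F21, expected mainly as the C9 epimer of 27.
  - Selective isobutyrylation as in step 16 would give the ester F22, and a periodinane oxidation (Dess–Martin reagent, NaHCO3) the C9 ketone F23.
  - NaBH4 reduction by the Felkin–Anh path would give 28.

Step 22.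
- What may go wrong: low simple diastereoselection at C17 or attack on the wrong face of the C8 ketone in the open transition state; slow addition to the hindered ketone; acetyl migration from O9 if a free alkoxide forms.
- Fallback (a metal enolate with a closed, chelated transition state in place of the Lewis-acid-mediated open one). It sets out from compound 34 and comes back at compound 38.
  - A Reformatsky-type addition of methyl 2-bromopropanoate with SmI2 in THF at −78 °C would give 38 directly; no new compound is formed on the way.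

## Further compounds

F1 | step 27 | C5=C6 vinyl bromide analogue of 33 (E/Z mixture, E drawn) | COc1ccc(COC/C(=C/Br)CC[C@H](OC(=O)C(C)C)[C@@]3(C)[C@@H](OCc4ccc(OC)cc4)C[C@@H](O[Si](C)(C)C(C)(C)C)C(=C)[C@@H]3[C@H](OC(C)=O)C5(COCc6ccc(OC)cc6)SCCCS5)cc1
F2 | step 27 | C8 ketone of the vinyl bromide series | COc1ccc(COC/C(=C/Br)CC[C@H](OC(=O)C(C)C)[C@@]3(C)[C@@H](OCc4ccc(OC)cc4)C[C@@H](O[Si](C)(C)C(C)(C)C)C(=C)[C@@H]3[C@H](OC(C)=O)C(=O)COCc5ccc(OC)cc5)cc1
F3 | step 27 | C8 tertiary alcohol of the vinyl bromide series | COc1ccc(COC/C(=C/Br)CC[C@H](OC(=O)C(C)C)[C@@]3(C)[C@@H](OCc4ccc(OC)cc4)C[C@@H](O[Si](C)(C)C(C)(C)C)C(=C)[C@@H]3[C@H](OC(C)=O)[C@](O)([C@@H](C)C(=O)OC)COCc5ccc(OC)cc5)cc1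
F4 | step 27 | C8 TES ether of the vinyl bromide series | COc1ccc(COC/C(=C/Br)CC[C@H](OC(=O)C(C)C)[C@@]3(C)[C@@H](OCc4ccc(OC)cc4)C[C@@H](O[Si](C)(C)C(C)(C)C)C(=C)[C@@H]3[C@H](OC(C)=O)[C@](O[Si](CC)(CC)CC)([C@@H](C)C(=O)OC)COCc5ccc(OC)cc5)cc1
F5 | step 27 | triol of the vinyl bromide series | OC/C(=C/Br)CC[C@H](OC(=O)C(C)C)[C@@]1(C)[C@@H](O)C[C@@H](O[Si](C)(C)C(C)(C)C)C(=C)[C@@H]1[C@H](OC(C)=O)[C@](O[Si](CC)(CC)CC)([C@@H](C)C(=O)OC)CO
F6 | step 27 | C16 TBS ether of the vinyl bromide series | CC(C)(C)[Si](C)(C)OC/C(=C/Br)CC[C@H](OC(=O)C(C)C)[C@@]1(C)[C@@H](O)C[C@@H](O[Si](C)(C)C(C)(C)C)C(=C)[C@@H]1[C@H](OC(C)=O)[C@](O[Si](CC)(CC)CC)([C@@H](C)C(=O)OC)CO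
F7 | step 27 | C7 aldehyde of the vinyl bromide series | CC(C)(C)[Si](C)(C)OC/C(=C/Br)CC[C@H](OC(=O)C(C)C)[C@@]1(C)[C@@H](O)C[C@@H](O[Si](C)(C)C(C)(C)C)C(=C)[C@@H]1[C@H](OC(C)=O)[C@](O[Si](CC)(CC)CC)([C@@H](C)C(=O)OC)C=O
F8 | step 27 | ten-membered 5-ene 7-ol with C16 TBS ether (alkene geometry open) | CC(C)(C)[Si](C)(C)OCC=1CC[C@H](OC(=O)C(C)C)[C@@]2(C)[C@@H](O)C[C@@H](O[Si](C)(C)C(C)(C)C)C(=C)[C@@H]2[C@H](OC(C)=O)[C@](O[Si](CC)(CC)CC)([C@@H](C)C(=O)OC)[C@@H](O)C=1
F9 | step 27 | 5-ene C14 acetate lactone with C16 TBS ether | CC(C)(C)[Si](C)(C)OCC=1CC[C@H](OC(=O)C(C)C)[C@@]2(C)[C@@H](OC(C)=O)C[C@@H](O[Si](C)(C)C(C)(C)C)C(=C)[C@@H]2[C@H](OC(C)=O)[C@]2(O[Si](CC)(CC)CC)[C@@H](C)C(=O)O[C@H]2C=1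
F10 | step 27 | 5-ene C14 acetate lactone with free C16 hydroxyl | OCC=1CC[C@H](OC(=O)C(C)C)[C@@]2(C)[C@@H](OC(C)=O)C[C@@H](O[Si](C)(C)C(C)(C)C)C(=C)[C@@H]2[C@H](OC(C)=O)[C@]2(O[Si](CC)(CC)CC)[C@@H](C)C(=O)O[C@H]2C=1
F11 | step 3 | (1R,2S,5R)-menthyl (E)-3-methyl-4-oxobut-2-enoate | CC(C)[C@@H]1CC[C@@H](C)C[C@H]1OC(=O)/C=C(\C)C=O
F12 | step 3 | menthyl ester analogue of cycloadduct 5 | O=C[C@@]1(C)[C@@H](OCc2ccc(OC)cc2)C=C(O[Si](C)(C)C(C)(C)C)C[C@@H]1C(=O)O[C@@H]1C[C@H](C)CC[C@H]1C(C)C
F13 | step 10 | (E)-1-[(4-methoxybenzyl)oxy]-5-(phenylthio)pent-1-en-3-one | COc1ccc(CO/C=C/C(=O)CCSc2ccccc2)cc1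
F14 | step 10 | (1E,3Z)-1-[(4-methoxybenzyl)oxy]-5-(phenylthio)-3-(tert-butyldimethylsilyloxy)penta-1,3-diene | COc1ccc(CO/C=C/C(O[Si](C)(C)C(C)(C)C)=C/CSc2ccccc2)cc1
F15 | step 10 | cycloadduct with C11 phenylthiomethyl group | O=C[C@@]1(C)[C@@H](OCc2ccc(OC)cc2)C=C(O[Si](C)(C)C(C)(C)C)[C@@H](CSc2ccccc2)[C@@H]1C(=O)OCC
F16 | step 10 | lactone silyl enol ether with C11 phenylthiomethyl group | COc1ccc(COCC2(OCCO2)CC[C@H](O3)[C@@]4(C)[C@@H](OCc5ccc(OC)cc5)C=C(O[Si](C)(C)C(C)(C)C)[C@@H](CSc6ccccc6)[C@@H]4C3=O)cc1
F17 | step 10 | C12 ketone with C11 phenylthiomethyl group | COc1ccc(COCC2(OCCO2)CC[C@H](O3)[C@@]4(C)[C@@H](OCc5ccc(OC)cc5)CC(=O)[C@@H](CSc6ccccc6)[C@@H]4C3=O)cc1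
F18 | step 10 | C12 axial alcohol with C11 phenylthiomethyl group | COc1ccc(COCC2(OCCO2)CC[C@H](O3)[C@@]4(C)[C@@H](OCc5ccc(OC)cc5)C[C@@H](O)[C@@H](CSc6ccccc6)[C@@H]4C3=O)cc1
F19 | step 10 | sulfoxide of F18 (sulfur configuration open) | COc1ccc(COCC2(OCCO2)CC[C@H](O3)[C@@]4(C)[C@@H](OCc5ccc(OC)cc5)C[C@@H](O)[C@@H](CS(=O)c6ccccc6)[C@@H]4C3=O)cc1
F20 | step 15 | lactol of 20 (anomer mixture) | COc1ccc(COCC2(OCCO2)CC[C@H](O3)[C@@]4(C)[C@@H](OCc5ccc(OC)cc5)C[C@@H](O[Si](C)(C)C(C)(C)C)C(=C)[C@@H]4C3O)cc1
F21 | step 15 | C9 epimer of diol 27 | COc1ccc(COCC2(OCCO2)CC[C@H](O)[C@@]3(C)[C@@H](OCc4ccc(OC)cc4)C[C@@H](O[Si](C)(C)C(C)(C)C)C(=C)[C@@H]3[C@@H](O)C5(COCc6ccc(OC)cc6)SCCCS5)cc1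
F22 | step 15 | C9 epimer of isobutyrate 28 | COc1ccc(COCC2(OCCO2)CC[C@H](OC(=O)C(C)C)[C@@]3(C)[C@@H](OCc4ccc(OC)cc4)C[C@@H](O[Si](C)(C)C(C)(C)C)C(=C)[C@@H]3[C@@H](O)C5(COCc6ccc(OC)cc6)SCCCS5)cc1
F23 | step 15 | C9 ketone with C2 isobutyrate | COc1ccc(COCC2(OCCO2)CC[C@H](OC(=O)C(C)C)[C@@]3(C)[C@@H](OCc4ccc(OC)cc4)C[C@@H](O[Si](C)(C)C(C)(C)C)C(=C)[C@@H]3C(=O)C5(COCc6ccc(OC)cc6)SCCCS5)cc1
F0 | step 22 | none | none
A1 | alternative 1 | ring A fused isoxazoline | N1=C2C[C@H](O[Si](C)(C)C(C)(C)C)[C@](C)(COCc3ccc(OC)cc3)[C@@H](COCc3ccccc3)[C@@H]2CO1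
A2 | alternative 2 | bicyclic 14-hydroxy-11(20)-ene butenolide | C1[C@H](O[Si](C)(C)C(C)(C)C)[C@@]2(C)[C@@H](O)CCC(=C)[C@@H]2[C@H](O[Si](C)(C)C(C)(C)C)C3=C(C)C(=O)O[C@H]3/C=C(C)\C1
A3 | alternative 3 | ring A C14 ketone with C1, C2 and C10 set | C=C(COCc1ccc(OC)cc1)CC[C@H](O)[C@@]2(C)C(=O)C[C@@H](O[Si](C)(C)C(C)(C)C)C(OC)(OC)[C@@H]2C=C
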